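The cyclopentane is cut at the ring bond between the isopropenyl-bearing CH and the ring CH that carries the CH2 link to the trione ring; this CH lies next to the methyl carbinol carbon, which comes unchanged from C3 of (S)-linalool (linalool C2 and C6 become the two new ring CH centres). One anodic oxidation of an enol ether tethered to an allylsilane closes that five-membered ring, sets both CH stereocentres, releases the isopropenyl group and delivers the link carbon as a dimethyl acetal. Its precursor is an open chain: a (3S)-3-silyloxy-3-methyl centre, a methyl enol ether on one side, a 2-methylallylsilane on the other. The derived aldehyde then reductively alkylates a resolved acyl trione.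

Key step: step 6

Remark: the acyl trione unit is written throughout in the enol form of the target drawing; in that form its quaternary ring carbon is C6 and is (R).
Remark: the aldehyde–allylsilane and the enol ether precursor are used as mixtures of double-bond isomers, since both alkene geometries are erased in the ring closure; (S)-linalool of high enantiomeric purity is assumed.

Step 1
Reactants: 1 (S)-(+)-linalool
Product: 2 tert-butyl{[(3S)-3,7-dimethylocta-1,6-dien-3-yl]oxy}dimethylsilane
Conditions: TBSOTf (1.3 equiv), 2,6-lutidine (2 equiv), CH2Cl2, −78 → 0 °C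
Reagents that add atoms: tert-butyldimethylsilyl trifluoromethanesulfonate, CC(C)(C)[Si](C)(C)OS(=O)(=O)C(F)(F)F
Why: Silyl ether formation with a silyl triflate and a hindered pyridine base should protect the tertiary allylic alcohol without ionising it, and the stereocentre is not touched.

Step 2
Reactants: 2 tert-butyl{[(3S)-3,7-dimethylocta-1,6-dien-3-yl]oxy}dimethylsilane
Product: 3 (2S)-2-[(tert-butyldimethylsilyl)oxy]-2-methylpentanedial
Conditions: O3, CH2Cl2, −78 °C; then Me2S, −78 °C → rt; used crude
Reagents that add atoms: ozone, [O-][O+]=O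
Why: Ozonolysis with reductive work-up should cleave both C=C bonds, turning linalool C2 and C6 into formyl carbons, while the quaternary silyloxy carbon cannot epimerise.

Step 3
Reactants: 4 ethyltriphenylphosphonium bromide
Product: 6 triphenyl[1-(trimethylsilyl)propan-2-yl]phosphonium iodide, via ethylidenetriphenylphosphorane 5 (not isolated)
Conditions: n-BuLi (1.0 equiv), THF, 0 °C; then ICH2SiMe3 (1.0 equiv), 0 °C → rt; salt filtered off
Reagents that add atoms: (iodomethyl)trimethylsilane, C[Si](C)(C)CI
Why: C-alkylation of a non-stabilised phosphorus ylide by a primary iodide (ylide alkylation) should give the beta-silyl phosphonium salt, which is racemic at a carbon that becomes sp2 in the next step.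

Step 4
Reactants: 6 triphenyl[1-(trimethylsilyl)propan-2-yl]phosphonium iodide; 3 (2S)-2-[(tert-butyldimethylsilyl)oxy]-2-methylpentanedial
Product: 8 (2S)-2-[(tert-butyldimethylsilyl)oxy]-2,6-dimethyl-7-(trimethylsilyl)hept-5-enal (E/Z mixture), via triphenyl[1-(trimethylsilyl)propan-2-ylidene]phosphorane 7 (not isolated)
Conditions: 6, n-BuLi (1.0 equiv), THF, −78 → 0 °C; then added to 3 (1.2 equiv), THF, −78 → −20 °C
Reagents that add atoms: none
Why: Wittig olefination in which the fully substituted ylide carbon should add much faster to the unhindered formyl group than to the neopentyl-type formyl group beside the quaternary silyloxy carbon, so that only the allylsilane end is built.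

Step 5
Reactants: 8 (2S)-2-[(tert-butyldimethylsilyl)oxy]-2,6-dimethyl-7-(trimethylsilyl)hept-5-enal
Product: 9 tert-butyl{[(3S)-1-methoxy-3,7-dimethyl-8-(trimethylsilyl)octa-1,6-dien-3-yl]oxy}dimethylsilane (E/Z mixture at C1=C2 and at C6=C7)
Conditions: MeOCH2PPh3Cl (2.5 equiv), KN(SiMe3)2 (2.4 equiv), THF, 0 °C; then 8, 0 °C → rt; Et3N-deactivated silica
Reagents that add atoms: (methoxymethyl)triphenylphosphonium chloride, COC[P+](c1ccccc1)(c1ccccc1)c1ccccc1.[Cl-]
Why: Wittig methoxymethylenation of the remaining non-enolisable aldehyde should install the methyl enol ether under basic conditions that the allylsilane and the silyl ether tolerate.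

Step 6
Reactants: 9 tert-butyl{[(3S)-1-methoxy-3,7-dimethyl-8-(trimethylsilyl)octa-1,6-dien-3-yl]oxy}dimethylsilane
Product: 10 tert-butyl{[(1S,2R,3S)-2-(dimethoxymethyl)-1-methyl-3-(prop-1-en-2-yl)cyclopentyl]oxy}dimethylsilane
Conditions: RVC anode, Pt cathode, undivided cell, constant current 8 mA, 2.2 F/mol, 0.1 M LiClO4, MeOH/THF (3:7), 2,6-lutidine (4 equiv), rt
Reagents that add atoms: methanol, CO
Why: One-electron oxidation of the enol ether at the carbon anode gives a radical cation whose carbon beta to oxygen (C2) is attacked by the gamma-carbon of the allylsilane (C6); the beta-silyl cation at C7 then hands Me3Si+ to methanol and becomes the isopropenyl group, while the alpha-methoxy radical at C1 is oxidised a second time and captured by methanol as the dimethyl acetal (2 F/mol, 2,6-lutidine buffering the protons). The closest known reaction type is the intramolecular anodic olefin coupling of enol ether radical cations with allylsilanes in methanol. The cyclopentane closes in a 5-exo-trig mode onto C6 with C7 exocyclic. The C6 centre is controlled by the C3 stereocentre: in the envelope-like transition state the C3–O bond should lie anti to the incoming C6, as in Felkin–Anh additions beside an alpha-silyloxy centre, which places the C3 methyl on the face toward which C7 points and gives isopropenyl cis to methyl; the C2 centre is controlled by the bulky C7 terminus turning away from C1, so the acetal carbon ends trans to isopropenyl and cis to the silyloxy group, and this centre remains correctable by enolisation at the aldehyde stage. The step needs facial selectivity at C6 relative to C3, ring closure faster than methanol capture of the radical cation, and loss of silicon instead of a proton from C7; these rest, in that order, on the bulky electron-withdrawing silyloxy group at quaternary C3, on the short gem-disubstituted tether together with the high nucleophilicity of the allylsilane, and on the C–Si bond aligned with the developing cation.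

Step 7
Reactants: 10 tert-butyl{[(1S,2R,3S)-2-(dimethoxymethyl)-1-methyl-3-(prop-1-en-2-yl)cyclopentyl]oxy}dimethylsilane
Product: 11 (1S,2R,3S)-2-(dimethoxymethyl)-1-methyl-3-(prop-1-en-2-yl)cyclopentan-1-ol
Conditions: Bu4NF (3 equiv), THF, 60 °C
Reagents that add atoms: none
Why: Fluoride-induced desilylation should free the tertiary alcohol while the acetal and the isopropenyl group are inert to fluoride and no stereocentre is touched.

Step 8
Reactants: 11 (1S,2R,3S)-2-(dimethoxymethyl)-1-methyl-3-(prop-1-en-2-yl)cyclopentan-1-ol
Product: 12 (1R,2S,5S)-2-hydroxy-2-methyl-5-(prop-1-en-2-yl)cyclopentane-1-carbaldehyde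
Conditions: PPTS (0.2 equiv), acetone/H2O (9:1), 40 °C
Reagents that add atoms: water, O
Why: Mild acid-catalysed acetal hydrolysis should give the aldehyde, and because 12 has the formyl group trans to isopropenyl and cis (hydrogen-bonded) to the hydroxyl it is the thermodynamic isomer, so any C1 epimer carried from step 6 should converge on it through the enol.

Step 9
Reactants: 13 (R)-2-methylbutanoic acid; 14 2-methylphloroglucinol
Product: 16 (2R)-2-methyl-1-(2,4,6-trihydroxy-3-methylphenyl)butan-1-one, via (R)-2-methylbutanoyl chloride 15 (not isolated)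
Conditions: 13, (COCl)2, DMF (cat.), CH2Cl2, 0 °C → rt; then 14, AlCl3 (3.5 equiv), PhNO2/CH2Cl2, 0 °C → rt; aq. HCl
Reagents that add atoms: oxalyl chloride, O=C(Cl)C(=O)Cl (supplies only the chlorine of intermediate 15)
Why: Friedel–Crafts C-acylation at one of the two equivalent free positions of the electron-rich ring should give the mono-ketone, and low temperature without base should keep the alpha stereocentre of the acyl group from enolising.

Step 10
Reactants: 16 (2R)-2-methyl-1-(2,4,6-trihydroxy-3-methylphenyl)butan-1-one; 17 prenyl bromide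
Product: 18 (6RS)-3,5-dihydroxy-6-methyl-6-(3-methylbut-2-en-1-yl)-2-[(2R)-2-methylbutanoyl]cyclohexa-2,4-dien-1-one (both C6 epimers)
Conditions: NaOMe (2.2 equiv), MeOH, 0 °C; then 17 (1.05 equiv), 0 °C → rt; aq. HCl
Reagents that add atoms: none
Why: Alkylative dearomatisation of the acylphloroglucinol anion at its methyl-bearing carbon should create the quaternary centre and leave the other ring CH free; the remote acyl stereocentre gives no facial bias, so both C6 epimers are expected in comparable amounts.

Step 11
Reactants: 18 (6RS)-3,5-dihydroxy-6-methyl-6-(3-methylbut-2-en-1-yl)-2-[(2R)-2-methylbutanoyl]cyclohexa-2,4-dien-1-one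
Product: 19 (6R)-3,5-dihydroxy-6-methyl-6-(3-methylbut-2-en-1-yl)-2-[(2R)-2-methylbutanoyl]cyclohexa-2,4-dien-1-one
Conditions: preparative HPLC, amylose tris(3,5-dimethylphenylcarbamate) phase, hexane/i-PrOH with 0.1% TFA, rt
Reagents that add atoms: none
Why: Chromatographic resolution on a chiral stationary phase should separate the two epimers, which differ only at ring C6, and the configuration of the collected epimer would be assigned by X-ray or ECD before use.

Step 12
Reactants: 12 (1R,2S,5S)-2-hydroxy-2-methyl-5-(prop-1-en-2-yl)cyclopentane-1-carbaldehyde; 19 (6R)-3,5-dihydroxy-6-methyl-6-(3-methylbut-2-en-1-yl)-2-[(2R)-2-methylbutanoyl]cyclohexa-2,4-dien-1-one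
Product: 21 (6R)-3,5-dihydroxy-4-{[(1R,2S,5S)-2-hydroxy-2-methyl-5-(prop-1-en-2-yl)cyclopentyl]methyl}-6-methyl-6-(3-methylbut-2-en-1-yl)-2-[(2R)-2-methylbutanoyl]cyclohexa-2,4-dien-1-one (the target), via Knoevenagel alkylidene trione 20 (not isolated)
Conditions: L-proline (10 mol%), Hantzsch ester (1.2 equiv), CH2Cl2, rt
Reagents that add atoms: none
Why: Three-component reductive alkylation (Knoevenagel condensation, then conjugate hydride transfer from the Hantzsch ester) should join the acidic ring CH of 19 to the formyl carbon and reduce the alkylidene trione before it can add a second trione; no stereocentre is formed or disturbed.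

Compound list
1 | (S)-(+)-linalool, (3S)-3,7-dimethylocta-1,6-dien-3-ol | C=C[C@@](C)(O)CCC=C(C)C | starting material
2 | tert-butyl{[(3S)-3,7-dimethylocta-1,6-dien-3-yl]oxy}dimethylsilane | C=C[C@@](C)(O[Si](C)(C)C(C)(C)C)CCC=C(C)C | intermediate
3 | (2S)-2-[(tert-butyldimethylsilyl)oxy]-2-methylpentanedial | O=C[C@@](C)(O[Si](C)(C)C(C)(C)C)CCC=O | intermediate
4 | ethyltriphenylphosphonium bromide | CC[P+](c1ccccc1)(c1ccccc1)c1ccccc1.[Br-] | starting material
5 | ethylidenetriphenylphosphorane | CC=P(c1ccccc1)(c1ccccc1)c1ccccc1 | intermediate (not isolated)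
6 | triphenyl[1-(trimethylsilyl)propan-2-yl]phosphonium iodide (racemic) | CC(C[Si](C)(C)C)[P+](c1ccccc1)(c1ccccc1)c1ccccc1.[I-] | intermediate
7 | triphenyl[1-(trimethylsilyl)propan-2-ylidene]phosphorane | CC(C[Si](C)(C)C)=P(c1ccccc1)(c1ccccc1)c1ccccc1 | intermediate (not isolated)
8 | (2S)-2-[(tert-butyldimethylsilyl)oxy]-2,6-dimethyl-7-(trimethylsilyl)hept-5-enal, E/Z mixture at C5=C6 | O=C[C@@](C)(O[Si](C)(C)C(C)(C)C)CCC=C(C)C[Si](C)(C)C | intermediate
9 | tert-butyl{[(3S)-1-methoxy-3,7-dimethyl-8-(trimethylsilyl)octa-1,6-dien-3-yl]oxy}dimethylsilane, geometric isomers at C1=C2 and C6=C7 (the 1E,6E isomer is one component) | COC=C[C@@](C)(O[Si](C)(C)C(C)(C)C)CCC=C(C)C[Si](C)(C)C | intermediate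
10 | tert-butyl{[(1S,2R,3S)-2-(dimethoxymethyl)-1-methyl-3-(prop-1-en-2-yl)cyclopentyl]oxy}dimethylsilane | C=C(C)[C@H]1CC[C@](C)(O[Si](C)(C)C(C)(C)C)[C@@H]1C(OC)OC | intermediate
11 | (1S,2R,3S)-2-(dimethoxymethyl)-1-methyl-3-(prop-1-en-2-yl)cyclopentan-1-ol | C=C(C)[C@H]1CC[C@](C)(O)[C@@H]1C(OC)OC | intermediate
12 | (1R,2S,5S)-2-hydroxy-2-methyl-5-(prop-1-en-2-yl)cyclopentane-1-carbaldehyde | C=C(C)[C@H]1CC[C@](C)(O)[C@@H]1C=O | intermediate
13 | (R)-2-methylbutanoic acid | CC[C@@H](C)C(=O)O | starting material
14 | 2-methylphloroglucinol (2-methylbenzene-1,3,5-triol) | Cc1c(O)cc(O)cc1O | starting material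
15 | (R)-2-methylbutanoyl chloride | CC[C@@H](C)C(=O)Cl | intermediate (not isolated)
16 | (2R)-2-methyl-1-(2,4,6-trihydroxy-3-methylphenyl)butan-1-one | CC[C@@H](C)C(=O)c1c(O)cc(O)c(C)c1O | intermediate
17 | prenyl bromide (1-bromo-3-methylbut-2-ene) | CC(C)=CCBr | starting material
18 | (6RS)-3,5-dihydroxy-6-methyl-6-(3-methylbut-2-en-1-yl)-2-[(2R)-2-methylbutanoyl]cyclohexa-2,4-dien-1-one, both C6 epimers | CC[C@@H](C)C(=O)C1=C(O)C=C(O)C(C)(CC=C(C)C)C1=O | intermediate
19 | (6R)-3,5-dihydroxy-6-methyl-6-(3-methylbut-2-en-1-yl)-2-[(2R)-2-methylbutanoyl]cyclohexa-2,4-dien-1-one | CC[C@@H](C)C(=O)C1=C(O)C=C(O)[C@@](C)(CC=C(C)C)C1=O | intermediate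
20 | Knoevenagel alkylidene trione: the formyl carbon of 12 doubly bonded to ring C4 of 19, all stereocentres as in 12 and 19, exocyclic C=C geometry open | C=C(C)[C@H]1CC[C@](C)(O)[C@@H]1C=C1C(=O)[C@@](C)(CC=C(C)C)C(=O)C(C(=O)[C@H](C)CC)=C1O | intermediate (not isolated)
21 | (6R)-3,5-dihydroxy-4-{[(1R,2S,5S)-2-hydroxy-2-methyl-5-(prop-1-en-2-yl)cyclopentyl]methyl}-6-methyl-6-(3-methylbut-2-en-1-yl)-2-[(2R)-2-methylbutanoyl]cyclohexa-2,4-dien-1-one (CNP0299585.1) | C=C(C)[C@H]1CC[C@](C)(O)[C@@H]1CC1=C(O)[C@@](C)(CC=C(C)C)C(=O)C(C(=O)[C@H](C)CC)=C1O | target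

Total step count: 12 (eleven reactions and one chromatographic resolution).
Longest linear sequence: 8 steps (steps 1, 2, 4, 5, 6, 7, 8 and 12, from (S)-linalool).

Steps most likely to fail

1. Step 6. What may go wrong: loss of facial control. A competing transition state with the C3 methyl, not the silyloxy group, anti to the forming bond relieves a methyl/C7 contact and would place the isopropenyl group cis to oxygen. Methanol capture of the radical cation before ring closure is the second possibility. Fallback, setting out from 8 and returning at 10: the same C2–C6 bond would be made by closed-shell chemistry with an external control element. Aldehyde 8 would be treated with Me2AlCl (2.5 equiv, CH2Cl2, −78 °C). The aluminium centre should bridge the aldehyde oxygen and the silyloxy oxygen, the tethered allylsilane attacks the chelated formyl carbon (intramolecular Hosomi–Sakurai reaction), and C7 has to stay away from the chelate ring. This fixes isopropenyl trans to oxygen and should give the cyclopentanol (2S,5R)-2-[(tert-butyldimethylsilyl)oxy]-2-methyl-5-(prop-1-en-2-yl)cyclopentan-1-ol F1 (carbinol carbon of either configuration). Dess–Martin oxidation would give the ketone (2S,5R)-2-[(tert-butyldimethylsilyl)oxy]-2-methyl-5-(prop-1-en-2-yl)cyclopentan-1-one F2. Methoxymethylenation at low temperature (MeOCH2PPh3Cl, KN(SiMe3)2, THF, −78 → 0 °C) would give the enol ether tert-butyl{[(1S,3R)-2-(methoxymethylidene)-1-methyl-3-(prop-1-en-2-yl)cyclopentyl]oxy}dimethylsilane F3. PPTS in methanol would then add methanol across the enol ether to return to acetal 10, formed together with its epimer at the acetal-bearing ring carbon; both converge on 12 in step 8.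

2. Step 10. What may go wrong: attack of prenyl bromide at the unsubstituted ring carbon (which re-aromatises to the C-prenyl isomer), at oxygen, or a second alkylation, so that little of the quaternary product forms. Fallback, setting out from 16 and 12 and returning at 21: the free ring position would first be filled with the side chain it must carry anyway. Reductive alkylation of the aromatic ketone 16 with aldehyde 12 (L-proline, Hantzsch ester, CH2Cl2) would give the fully substituted acylphloroglucinol (2R)-1-[2,4,6-trihydroxy-3-{[(1R,2S,5S)-2-hydroxy-2-methyl-5-(prop-1-en-2-yl)cyclopentyl]methyl}-5-methylphenyl]-2-methylbutan-1-one F4. Its dearomatising prenylation (NaOMe, MeOH, 17) can then only occur at the methyl-bearing carbon or at the far more hindered carbon bearing the cyclopentylmethyl group. It should give 21 together with the (6S)-epimer of 21 F5, and the chromatographic resolution would be moved to this last stage.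

3. Step 12. What may go wrong: loss of the beta-hydroxy aldehyde by amine-promoted dehydration or retro-aldol ring opening before its hindered formyl group condenses. Fallback, setting out from 10 and returning at 21: the silyl ether would be kept through the coupling. Hydrolysis of 10 (PPTS, acetone/H2O) would give the silyloxy aldehyde (1R,2S,5S)-2-[(tert-butyldimethylsilyl)oxy]-2-methyl-5-(prop-1-en-2-yl)cyclopentane-1-carbaldehyde F6, which cannot undergo retro-aldol cleavage. The same reductive alkylation with 19 would give the tert-butyldimethylsilyl ether of 21 at the cyclopentanol oxygen F7, and fluoride desilylation (Bu4NF, THF, 50 °C) would be the final operation.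

Further compounds
F1 | step 6 | (2S,5R)-2-[(tert-butyldimethylsilyl)oxy]-2-methyl-5-(prop-1-en-2-yl)cyclopentan-1-ol (C1 of either configuration) | C=C(C)[C@H]1CC[C@](C)(O[Si](C)(C)C(C)(C)C)C1O
F2 | step 6 | (2S,5R)-2-[(tert-butyldimethylsilyl)oxy]-2-methyl-5-(prop-1-en-2-yl)cyclopentan-1-one | C=C(C)[C@H]1CC[C@](C)(O[Si](C)(C)C(C)(C)C)C1=O
F3 | step 6 | tert-butyl{[(1S,3R)-2-(methoxymethylidene)-1-methyl-3-(prop-1-en-2-yl)cyclopentyl]oxy}dimethylsilane (E/Z) | C=C(C)[C@H]1CC[C@](C)(O[Si](C)(C)C(C)(C)C)C1=COC
F4 | step 10 | (2R)-1-[2,4,6-trihydroxy-3-{[(1R,2S,5S)-2-hydroxy-2-methyl-5-(prop-1-en-2-yl)cyclopentyl]methyl}-5-methylphenyl]-2-methylbutan-1-one | C=C(C)[C@H]1CC[C@](C)(O)[C@@H]1Cc1c(O)c(C)c(O)c(C(=O)[C@H](C)CC)c1O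
F5 | step 10 | (6S)-epimer of 21 | C=C(C)[C@H]1CC[C@](C)(O)[C@@H]1CC1=C(O)[C@](C)(CC=C(C)C)C(=O)C(C(=O)[C@H](C)CC)=C1O
F6 | step 12 | (1R,2S,5S)-2-[(tert-butyldimethylsilyl)oxy]-2-methyl-5-(prop-1-en-2-yl)cyclopentane-1-carbaldehyde | C=C(C)[C@H]1CC[C@](C)(O[Si](C)(C)C(C)(C)C)[C@@H]1C=O
F7 | step 12 | tert-butyldimethylsilyl ether of 21 at the cyclopentanol oxygen | C=C(C)[C@H]1CC[C@](C)(O[Si](C)(C)C(C)(C)C)[C@@H]1CC1=C(O)[C@@](C)(CC=C(C)C)C(=O)C(C(=O)[C@H](C)CC)=C1O
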